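Late in the north-east run, at 43 s, the reading of product is 0.0925 M, and two chemists disagree about what that reading means. These are the flasks, the readings and the questions.

| flask | starting material | partner | free catalyst | time |
|---|---|---|---|---|
| north-east | 0.200 M | 0.500 M | 0.00200 M |  |
| south | 0.100 M | 0.400 M | 0.00200 M |  |
| north | 0.200 M | 0.500 M | 0.00100 M |  |
| south-west | 1.00 M | 0.500 M | 0.00200 M | 43 s |

| run | time / s | [product] / M |
|---|---|---|
| north-east run | 2.4 | 0.0085 |
| north-east run | 7.4 | 0.0251 |
| north-east run | 14 | 0.0429 |
| north-east run | 22 | 0.0604 |
| north-east run | 32 | 0.0766 |
| north-east run | 43 | 0.0925 |
| south run | 2.4 | 0.0032 |
| south run | 7.4 | 0.0098 |
| south run | 14 | 0.0191 |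
| south run | 22 | 0.0269 |
| south run | 32 | 0.0344 |
| south run | 43 | 0.0433 |
| north run | 2.4 | 0.0050 |
| north run | 7.4 | 0.0139 |
| north run | 14 | 0.0258 |
| north run | 22 | 0.0381 |
| north run | 32 | 0.0509 |
| north run | 43 | 0.0636 |

(standard deviation of a reading: 6 × 10⁻⁴ M)

- Overall: starting material + partner -> product, with free catalyst as catalyst.
- Constant volume, constant temperature.
- What is held in complexes is read along with the free species.
- "The second partner" is partner.
- An order is taken over about fifteen percent of the charge, up and down.

* the power of [free catalyst] that the first rate follows, about the charge of the north-east run; measure it at two percent of starting material made into product
* the south run starts with 0.100 M less of starting material and of partner than the north-east run, and with no product. Compared where both hold the same amount of starting material, once fifteen percent of what the south run was charged with has turned into product, is the south run faster, slower or alike (within a tenth)?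
* product in the south-west run at 43 s, as a share of the starting material charged
* which of these the readings show (the second partner ties up the catalyst / the substrate is lost by itself / the substrate pairs with itself / the second partner is lost in pairs / the product ties up the catalyst)

The first chemist holds to a plain rate: a constant times [starting material] times [partner]. Integrated, this makes the constant times the time equal to a quantity A: the logarithm of [partner]/[starting material], less its value at the start, over the difference of the two charges. In the north-east run A is 0.275 M⁻¹ at 7.4 s, so the constant is 0.0372 M⁻¹ s⁻¹. At 43 s A is 1.39 M⁻¹, which gives 0.0323 M⁻¹ s⁻¹, a lower constant than the early one. The first chemist keeps the early figure and, solving the same closed form for the south-west run, expects 35.5% of its charge.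

The second chemist, who made the forecast, divides the rate by one plus K[product]. K is the product brake, the inverse of the [product] at which the rate is halved with the other concentrations held; the usual term is product inhibition. The forecast reads the runs this way, saying “falls with product rather than time”, and gives 0.85, faster, 29.5% and the product ties up the catalyst, with K at 2.7 per molar.

My own reckoning keeps that view but gets another K. The integral becomes k times time = A + K·B, where B is the charge of starting material times the logarithm of its charge over what is left, less the same for the partner, over the same difference of charges. In the north-east run B is 0.00356 at the early reading and 0.0729 at the late one. The two readings therefore give a brake of 4.07 M⁻¹ and k of 0.0392 M⁻¹ s⁻¹.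

With these, the forecast's 0.295 M of product in the south-west run arrives at 47.7 s, later than 43 s, so I expect slightly less than the forecast. At equal [starting material] the south and north-east runs also hold equal [partner], since both charges of the south run are 0.100 M lower. The south run then holds 0.0150 M of product against 0.115 M, so I expect it faster by a factor of 1.38.

The simulation gives 27.9% for the south-west run, a catalyst power of 0.81, a south run that is faster, and the finding that the product ties up the catalyst.

    2 free catalyst ⇌ catalyst dimer, settled at all times (101.0 M⁻¹)
    free catalyst + starting material + partner → product + free catalyst (25.70 M⁻² s⁻¹)
    free catalyst + product ⇌ catalyst-product complex, settled at all times (6.500 M⁻¹)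

The first chemist's plain rate has its region early in the south run: at 2.4 s there, one plus K[product] is 1.01. Taken over the rate of the north-east run at equal [starting material], the rate of the south run comes to 1.4, beside the brake's 1.38. Put into the brake's closed form, the south-west result of 0.279 M of product falls at 41.8 s, against the 43 s of that result.

The earlier runs and the new flask come from a simulation from invented constants, noise included.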